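Divide the two charges before looking at any rate. Zeta held c(starting material) = 1.0 M and theta 0.30 M, so in percent of the charge the two flasks tie when zeta makes target 3.33 times as fast in M/h; I called this the tie ratio. Turned round, the question was whether zeta's rate over theta's stood clearly away from that ratio, on either side.

| flask | starting material | partner | protic impurity | free catalyst | remark | time |
|---|---|---|---|---|---|---|
| alder | 1 M | 0.33 M | 0.020 M | 50 mM | run made earlier |  |
| oak | 1 M | 0.60 M | 0.020 M | 50 mM | run made earlier |  |
| ash | 0.59 M | 1.2 M | 0.020 M | 50 mM | run made earlier |  |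
| zeta | 1.0 M | 1.20 M | 0.0200 M | 50 mM |  | 5.0 h |
| theta | 0.30 M | 0.300 M | 0.0200 M | 50 mM |  | 5.0 h |

| run | time / h | target / % | starting material / % |
|---|---|---|---|
| alder | 0.250 | 0.2 | 94.5 |
| alder | 0.500 | 0.9 | 93.8 |
| alder | 1.00 | 3.3 | 92.2 |
| alder | 2.00 | 4.3 | 89.5 |
| alder | 4.00 | 8.6 | 84.8 |
| oak | 0.667 | 2.3 | 92.3 |
| oak | 1.33 | 6.0 | 89.3 |
| oak | 2.00 | 8.4 | 86.7 |
| oak | 3.00 | 12.3 | 82.7 |
| oak | 4.00 | 15.9 | 78.6 |
| ash | 0.250 | 3.0 | 90.0 |
| ash | 0.500 | 5.1 | 86.7 |
| ash | 1.00 | 11.5 | 80.1 |
| ash | 2.00 | 21.9 | 68.9 |
| ash | 4.00 | 44.4 | 48.2 |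

(standard deviation of a reading: 0.5 percentage points)

* the winner by amount of target, in percent of the starting material charged; "neither" if no more than 2 percentage points parts them (zeta / theta / neither)
* how much target is there at the end, in percent of the starting material charged: zeta
* how much target is there at the end, in percent of the starting material charged: theta

- what was read earlier has a scatter of 0.5 percentage points, one standard deviation
- a reading or a percentage of target counts all its forms, free or not

I froze the rate. In ash, target came at 0.0678 M h⁻¹ in the first hour and 0.0664 M h⁻¹ from 2.00 h to 4.00 h, while starting material fell to 48.2%, so I took the rate as steady and zero order in starting material. Ash had zeta's c(partner), so I gave zeta its mean rate, 0.0655 M h⁻¹. Per c(partner), alder gave 0.0215 M h⁻¹ / 0.33 M, or 0.0652 h⁻¹, and oak 0.0663 h⁻¹, so I scaled alder in proportion to theta's c(partner) and got 0.0195 M h⁻¹.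

The rate ratio came to 3.35, about the tie ratio. My reckoning gave zeta 32.7% and theta 32.6%, a gap of 0.10 percentage points, smaller than the margin of 2 points, so I committed to neither. The forecast differed on the winner: it chose zeta, with 34% for zeta and 29% for theta: “The gap is small, but zeta is favoured.”

The flasks gave neither, with 32.8% for zeta and 33.3% for theta.

    starting material + free catalyst → catalyst intermediate A (k = 1.20 L mol⁻¹ min⁻¹)
    catalyst intermediate A ⇌ catalyst intermediate B (K = 4.40, k = 0.240 min⁻¹)
    partner + catalyst intermediate B ⇌ catalyst intermediate C (K = 0.480 L mol⁻¹, k = 1.20 L mol⁻¹ min⁻¹)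
    catalyst intermediate C → by-product + catalyst intermediate D (k = 0.0940 min⁻¹)
    catalyst intermediate D ⇌ free catalyst + target (K = 22.0 M, k = 2.70 min⁻¹)
    free catalyst + target ⇌ idle complex, settled at all times (K = 2.40 L mol⁻¹)
    partner + protic impurity → quenched reagent (k = 0.780 L mol⁻¹ min⁻¹)

Target comes by way of catalyst intermediate C, and at 2.50 h that form held 23.6% of the catalyst in zeta against 7.25% in theta, a ratio of 3.26 beside the tie ratio 3.33, while catalyst intermediate B, the resting state, held 51.3% and 70.4%. The neighbour of theta with 0.12 M of partner had theta's charge of starting material and so the same tie ratio; the alder scaling put zeta's rate over that neighbour's at 8.38, which divided by 3.33 is 2.51, and the neighbour gave 12.9% against zeta's 32.8%, a ratio of 2.54.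

The readings come from a simulation for an exercise; noise was put on by code.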